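**Retrosynthetic overview**
1. Target 29 comes from diimide reduction of alkene 28, which is made by Julia–Kocienski union (C11–C12) of decalin tetrazolyl sulfone 15 with dioxane aldehyde 27.
2. The decalin comes from one radical cascade on epoxy sulfolene 11: Cp2TiCl opens the epoxide, ring A closes (C4–C5), then ring B closes (key bond C9–C10) onto the ring-locked Z-alkene of 3-methyl-3-sulfolene, and C7–S β-scission gives the Δ7 alkene and a C11 sulfinate.
3. 11 comes from (R)-epoxygeranyl bromide 9 and sulfolene 10; 9 is built from 5-bromo-2-methylpent-2-ene, acetylide, Me3Al and ClCO2Me, with a Shi epoxidation setting C3 (removed later).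
4. The 1,2-dioxane is closed last in its own arm by hydroperoxide SN2 opening of a cis-β-lactone (C3); the tertiary C–OO (C6) comes from perhydrolysis of an epoxide derived from (R)-2-methylglycidol.
5. Ring order: ring A, then ring B (same step); dioxane in a separate arm; fragment union last.

Assumption: the SMILES is taken at face value, i.e. (2S,3S,6S) in the dioxane propanoate and 5R,9S,10R in the decalin (trans-decalin, C9 side chain anti to the C10 methyl). Drimane numbering (C1–C12) is used for the decalin and its chain.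

**Route**

Step 1
Reactants: 1 5-bromo-2-methylpent-2-ene; 2 lithium acetylide–ethylenediamine complex
Product: 3 6-methylhept-5-en-1-yne
Conditions: LiC≡CH·H2NCH2CH2NH2 (1.3 equiv), DMSO, 10 °C to rt
Reagents that add atoms: none
Why: SN2 alkylation of acetylide by a primary homoallylic bromide; no stereocentre is formed.

Step 2
Reactants: 3 6-methylhept-5-en-1-yne
Product: 5 methyl (2E)-3,7-dimethylocta-2,6-dienoate, via alkenyldimethylalane 4 (not isolated)
Conditions: Me3Al (2 equiv), Cp2ZrCl2 (0.2 equiv), CH2Cl2, rt; then ClCO2Me, 0 °C to rt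
Reagents that add atoms: trimethylaluminium, C[Al](C)C; methyl chloroformate, COC(=O)Cl
Why: Negishi zirconium-catalysed syn-carboalumination puts Me and Al cis on the alkyne and the alkenylalane is acylated with retention to the (E)-enoate; this methyl becomes the C10 methyl, and the alkene geometry is irrelevant later because C10 passes through a radical.

Step 3
Reactants: 5 methyl (2E)-3,7-dimethylocta-2,6-dienoate
Product: 6 methyl (2E)-5-[(2R)-3,3-dimethyloxiran-2-yl]-3-methylpent-2-enoate
Conditions: D-fructose-derived Shi ketone (0.3 equiv), Oxone (2KHSO5·KHSO4·K2SO4), K2CO3, Bu4NHSO4, MeCN/CH2(OMe)2/aq. Na2B4O7 buffer, 0 °C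
Reagents that add atoms: potassium peroxymonosulfate, [K+].OOS(=O)(=O)[O-]
Why: Shi asymmetric epoxidation (chiral dioxirane, spiro transition state) attacks only the electron-rich trisubstituted alkene because the enoate alkene is deactivated; the D-fructose-derived ketone gives the (R)-epoxide, which becomes C3 and fixes the absolute sense of the decalin.

Step 4
Reactants: 6 methyl (2E)-5-[(2R)-3,3-dimethyloxiran-2-yl]-3-methylpent-2-enoate
Product: 7 (2E)-5-[(2R)-3,3-dimethyloxiran-2-yl]-3-methylpent-2-en-1-ol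
Conditions: iBu2AlH (2.2 equiv), CH2Cl2, −78 °C; aqueous work-up
Reagents that add atoms: none
Why: 1,2-reduction of the enoate by the aluminium hydride at low temperature leaves the trisubstituted epoxide untouched.

Step 5
Reactants: 7 (2E)-5-[(2R)-3,3-dimethyloxiran-2-yl]-3-methylpent-2-en-1-ol
Product: 9 (3R)-3-[(3E)-5-bromo-3-methylpent-3-en-1-yl]-2,2-dimethyloxirane, via allylic mesylate 8 (not isolated)
Conditions: MsCl, Et3N, CH2Cl2, −40 °C; then LiBr, THF, −40 to 0 °C
Reagents that add atoms: methanesulfonyl chloride, CS(=O)(=O)Cl (into 8); lithium bromide, [Li+].[Br-]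
Why: mesylation followed by SN2 displacement with bromide gives the allylic bromide under non-acidic conditions that preserve the epoxide.

Step 6
Reactants: 9 (3R)-3-[(3E)-5-bromo-3-methylpent-3-en-1-yl]-2,2-dimethyloxirane; 10 3-methyl-2,5-dihydrothiophene 1,1-dioxide
Product: 11 2-{(2E)-5-[(2R)-3,3-dimethyloxiran-2-yl]-3-methylpent-2-en-1-yl}-3-methyl-2,5-dihydrothiophene 1,1-dioxide (1:1 epimers at ring C2, which is C7)
Conditions: LiN(SiMe3)2 (1.1 equiv) added to 9 + 10 in THF/HMPA (4:1), −78 °C
Reagents that add atoms: none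
Why: alkylation of the sulfone-stabilised allyl anion, formed regioselectively at the CH2 next to the methyl-bearing carbon and trapped in situ (SN2); the new C7 centre forms without control and is destroyed in step 7.

Step 7
Reactants: 11 epoxy sulfolene
Product: 12 sodium [(1S,4aS,6R,8aR)-6-hydroxy-2,5,5,8a-tetramethyl-1,4,4a,5,6,7,8,8a-octahydronaphthalen-1-yl]methanesulfinate
Conditions: Cp2TiCl2 (2.5 equiv), Mn dust (8 equiv), THF (0.01 M, slow addition of 11), rt; then 1 M aq. NaOH, sulfinate taken from the aqueous phase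
Reagents that add atoms: sodium hydroxide, [Na+].[OH-]
Why: Proposed new method: Cp2TiCl (trivalent titanium) opens the epoxide to the tertiary C4 radical and 6-endo closure gives ring A and the C10 radical as in known titanocene epoxypolyene cyclisations (chair, OTi equatorial, so C3 sets C5); the new element is the second 6-endo attack of C10 on C9 of the sulfolene, whose ring-locked Z geometry forces C11 axial and anti to the C10 methyl in a chair/bridged transition state (sets C9 and C10, trans-decalin), after which β-scission of the axial C7–S bond (allyl sulfone addition–fragmentation) gives the Δ7 alkene and a C11 sulfonyl radical that is reduced to the sulfinate; only the C7 epimer that can bridge the face syn to H5 closes, so the ceiling is about half of 11 and the neutral monocyclic by-products stay in the organic phase.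

Step 8
Reactants: 12 sodium sulfinate
Product: 13 5-({[(1S,4aS,6R,8aR)-6-hydroxy-2,5,5,8a-tetramethyl-1,4,4a,5,6,7,8,8a-octahydronaphthalen-1-yl]methyl}sulfonyl)-1-phenyl-1H-tetrazole
Conditions: 5-chloro-1-phenyl-1H-tetrazole (1.5 equiv), DMF, 60 °C
Reagents that add atoms: 5-chloro-1-phenyl-1H-tetrazole, Clc1nnnn1-c1ccccc1
Why: SNAr S-arylation of the sulfinate on the activated chlorotetrazole gives the Julia–Kocienski sulfone without touching any stereocentre.

Step 9
Reactants: 13 hydroxy tetrazolyl sulfone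
Product: 14 O-ester of 13 at the C3 hydroxyl with 1H-imidazole-1-carbothioic acid (stereocentres as in 13)
Conditions: 1,1'-thiocarbonyldiimidazole, DMAP (cat.), ClCH2CH2Cl, 70 °C
Reagents that add atoms: 1,1'-thiocarbonyldiimidazole, S=C(n1ccnc1)n1ccnc1
Why: thioacylation of the equatorial secondary alcohol under base-free conditions (the sulfone α-CH2 is acidic) prepares the Barton–McCombie deoxygenation.

Step 10
Reactants: 14 thiocarbonylimidazolide
Product: 15 1-phenyl-5-({[(1S,4aR,8aR)-2,5,5,8a-tetramethyl-1,4,4a,5,6,7,8,8a-octahydronaphthalen-1-yl]methyl}sulfonyl)-1H-tetrazole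
Conditions: (Me3Si)3SiH, AIBN (cat.), toluene, 85 °C
Reagents that add atoms: none
Why: Barton–McCombie radical deoxygenation removes the C3 oxygen that served as control element; the alkyl heteroaryl sulfone and the trisubstituted alkene are inert to the silyl radical chain.

Step 11
Reactants: 16 [(2R)-2-methyloxiran-2-yl]methanol ((R)-2-methylglycidol)
Product: 17 [(2S)-2-methyloxiran-2-yl]methyl 4-methylbenzenesulfonate
Conditions: TsCl, Et3N, DMAP (cat.), CH2Cl2, 0 °C
Reagents that add atoms: 4-methylbenzenesulfonyl chloride, Cc1ccc(cc1)S(=O)(=O)Cl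
Why: O-sulfonylation of the primary alcohol; the quaternary centre is untouched (the descriptor changes only through priorities).

Step 12
Reactants: 17 glycidyl tosylate; 18 allylmagnesium bromide
Product: 20 (2S)-2-(but-3-en-1-yl)-2-methyloxirane, via tosyloxy alcohol 19 (not isolated)
Conditions: 18 (1.3 equiv), CuI (0.1 equiv), THF, −40 to −20 °C; H2O quench; then K2CO3, MeOH, 0 °C to rt
Reagents that add atoms: none
Why: copper-catalysed Grignard opening of the epoxide at its CH2, then 3-exo-tet displacement of the tosylate by the tertiary alkoxide (epoxide transposition); the C–O bond at the quaternary carbon is never broken, so its configuration is kept.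

Step 13
Reactants: 20 (2S)-2-(but-3-en-1-yl)-2-methyloxirane
Product: 21 3-[(2S)-2-methyloxiran-2-yl]propanal
Conditions: O3, CH2Cl2, −78 °C; then Me2S, −78 °C to rt
Reagents that add atoms: ozone, [O-][O+]=O
Why: ozonolysis of the terminal alkene with reductive work-up; the epoxide is inert and the volatile aldehyde is used directly.

Step 14
Reactants: 21 3-[(2S)-2-methyloxiran-2-yl]propanal; 22 propanoyl chloride
Product: 23 (3S,4R)-3-methyl-4-{2-[(2S)-2-methyloxiran-2-yl]ethyl}oxetan-2-one
Conditions: O-trimethylsilylquinidine (0.1 equiv), LiClO4 (1 equiv), iPr2NEt, CH2Cl2/Et2O, −78 °C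
Reagents that add atoms: none
Why: cinchona alkaloid/LiClO4-catalysed acyl halide–aldehyde cyclocondensation (formal [2+2] of in situ methylketene through a chiral ammonium enolate and a closed aldol transition state) gives the cis-β-lactone, with both new centres (later C2 and C3 of the propanoate unit) set by the catalyst.

Step 15
Reactants: 23 epoxy β-lactone
Product: 24 (3S,4R)-4-[(3R)-3-hydroperoxy-4-hydroxy-3-methylbutyl]-3-methyloxetan-2-one
Conditions: H2O2 (anhydrous, in Et2O, 8 equiv), H3PMo12O40 (0.02 equiv), Et2O, 0 °C to rt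
Reagents that add atoms: hydrogen peroxide, OO
Why: phosphomolybdic acid-catalysed perhydrolysis of the 2,2-disubstituted epoxide, in which H2O2 attacks the tertiary carbon with inversion (borderline SN2); this sets the quaternary peroxy carbon (dioxane C6) and frees the CH2OH handle (C12).

Step 16
Reactants: 24 hydroperoxy β-lactone
Product: 26 methyl (2S)-2-[(3S,6R)-6-(hydroxymethyl)-6-methyl-1,2-dioxan-3-yl]propanoate, via caesium carboxylate 25 (not isolated)
Conditions: Cs2CO3 (1.1 equiv), DMF (0.01 M), 0 °C; then MeI, 0 °C to rt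
Reagents that add atoms: iodomethane, CI
Why: Proposed new method: the hydroperoxide anion (α-effect nucleophile) attacks the β-carbon of the β-lactone intramolecularly (6-exo-tet, alkyl–oxygen cleavage with inversion), turning the cis (2,3-syn) lactone into the 2,3-anti (erythro) dioxane carboxylate, which is O-methylated in the same flask; the closest known reactions are SN2 openings of 4-alkyl β-lactones by azide, thiolate or carboxylate and hydroperoxide cyclisations onto secondary sulfonates.

Step 17
Reactants: 26 hydroxymethyl dioxane ester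
Product: 27 methyl (2S)-2-[(3S,6R)-6-formyl-6-methyl-1,2-dioxan-3-yl]propanoate
Conditions: Dess–Martin periodinane, CH2Cl2, 0 °C to rt
Reagents that add atoms: none
Why: Dess–Martin oxidation of the primary alcohol is compatible with the peroxide and ester, and the aldehyde has no α-hydrogen to epimerise.

Step 18
Reactants: 15 decalin tetrazolyl sulfone; 27 dioxane aldehyde
Product: 28 methyl (2S)-2-[(3S,6R)-6-methyl-6-{(E)-2-[(1S,4aR,8aR)-2,5,5,8a-tetramethyl-1,4,4a,5,6,7,8,8a-octahydronaphthalen-1-yl]ethenyl}-1,2-dioxan-3-yl]propanoate (E major)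
Conditions: KN(SiMe3)2 (1.1 equiv) added to 15 + 27 in MeOCH2CH2OMe, −60 °C to rt
Reagents that add atoms: none
Why: Julia–Kocienski olefination (addition, Smiles rearrangement, loss of SO2 and tetrazolone) forms the C11–C12 bond; the alkene geometry is irrelevant and the in situ protocol limits base contact with the peroxy ester.

Step 19
Reactants: 28 alkene
Product: 29 methyl (2S)-2-[(3S,6S)-6-methyl-6-{2-[(1S,4aR,8aR)-2,5,5,8a-tetramethyl-1,4,4a,5,6,7,8,8a-octahydronaphthalen-1-yl]ethyl}-1,2-dioxan-3-yl]propanoate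
Conditions: KO2CN=NCO2K, AcOH, MeOH/CH2Cl2, 0 °C to rt (repeated charges)
Reagents that add atoms: none
Why: diimide syn-hydrogenation reduces the disubstituted alkene but not the trisubstituted ring alkene or the O–O bond, and no stereocentre is touched.

**Compound list**
1 | 5-bromo-2-methylpent-2-ene | CC(C)=CCCBr | starting material
2 | lithium acetylide–ethylenediamine complex | [Li+].[C-]#C.NCCN | starting material
3 | 6-methylhept-5-en-1-yne | CC(C)=CCCC#C | intermediate
4 | [(1E)-2,6-dimethylhepta-1,5-dien-1-yl]dimethylalane | C[Al](C)/C=C(\C)CCC=C(C)C | intermediate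
5 | methyl (2E)-3,7-dimethylocta-2,6-dienoate | COC(=O)/C=C(\C)CCC=C(C)C | intermediate
6 | methyl (2E)-5-[(2R)-3,3-dimethyloxiran-2-yl]-3-methylpent-2-enoate | COC(=O)/C=C(\C)CC[C@H]1OC1(C)C | intermediate
7 | (2E)-5-[(2R)-3,3-dimethyloxiran-2-yl]-3-methylpent-2-en-1-ol | OC/C=C(\C)CC[C@H]1OC1(C)C | intermediate
8 | (2E)-5-[(2R)-3,3-dimethyloxiran-2-yl]-3-methylpent-2-en-1-yl methanesulfonate | CS(=O)(=O)OC/C=C(\C)CC[C@H]1OC1(C)C | intermediate
9 | (3R)-3-[(3E)-5-bromo-3-methylpent-3-en-1-yl]-2,2-dimethyloxirane | BrC/C=C(\C)CC[C@H]1OC1(C)C | intermediate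
10 | 3-methyl-2,5-dihydrothiophene 1,1-dioxide | CC1=CCS(=O)(=O)C1 | starting material
11 | 2-{(2E)-5-[(2R)-3,3-dimethyloxiran-2-yl]-3-methylpent-2-en-1-yl}-3-methyl-2,5-dihydrothiophene 1,1-dioxide (epimers at ring C2) | CC1=CCS(=O)(=O)C1C/C=C(\C)CC[C@H]1OC1(C)C | intermediate
12 | sodium [(1S,4aS,6R,8aR)-6-hydroxy-2,5,5,8a-tetramethyl-1,4,4a,5,6,7,8,8a-octahydronaphthalen-1-yl]methanesulfinate | [Na+].[O-]S(=O)C[C@H]1C(C)=CC[C@@H]2C(C)(C)[C@H](O)CC[C@]21C | intermediate
13 | 5-({[(1S,4aS,6R,8aR)-6-hydroxy-2,5,5,8a-tetramethyl-1,4,4a,5,6,7,8,8a-octahydronaphthalen-1-yl]methyl}sulfonyl)-1-phenyl-1H-tetrazole | O=S(=O)(C[C@H]1C(C)=CC[C@@H]2C(C)(C)[C@H](O)CC[C@]21C)c1nnnn1-c1ccccc1 | intermediate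
14 | O-ester of 13 (C3 hydroxyl) with 1H-imidazole-1-carbothioic acid | O=S(=O)(C[C@H]1C(C)=CC[C@@H]2C(C)(C)[C@H](OC(=S)n3ccnc3)CC[C@]21C)c1nnnn1-c1ccccc1 | intermediate
15 | 1-phenyl-5-({[(1S,4aR,8aR)-2,5,5,8a-tetramethyl-1,4,4a,5,6,7,8,8a-octahydronaphthalen-1-yl]methyl}sulfonyl)-1H-tetrazole | O=S(=O)(C[C@H]1C(C)=CC[C@@H]2C(C)(C)CCC[C@]21C)c1nnnn1-c1ccccc1 | intermediate
16 | [(2R)-2-methyloxiran-2-yl]methanol | C[C@@]1(CO)CO1 | starting material
17 | [(2S)-2-methyloxiran-2-yl]methyl 4-methylbenzenesulfonate | C[C@@]1(COS(=O)(=O)c2ccc(C)cc2)CO1 | intermediate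
18 | allylmagnesium bromide | C=CC[Mg]Br | starting material
19 | (2S)-2-hydroxy-2-methylhex-5-en-1-yl 4-methylbenzenesulfonate | C=CCC[C@](C)(O)COS(=O)(=O)c1ccc(C)cc1 | intermediate
20 | (2S)-2-(but-3-en-1-yl)-2-methyloxirane | C=CCC[C@@]1(C)CO1 | intermediate
21 | 3-[(2S)-2-methyloxiran-2-yl]propanal | O=CCC[C@@]1(C)CO1 | intermediate
22 | propanoyl chloride | CCC(=O)Cl | starting material
23 | (3S,4R)-3-methyl-4-{2-[(2S)-2-methyloxiran-2-yl]ethyl}oxetan-2-one | C[C@H]1[C@@H](CC[C@@]2(C)CO2)OC1=O | intermediate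
24 | (3S,4R)-4-[(3R)-3-hydroperoxy-4-hydroxy-3-methylbutyl]-3-methyloxetan-2-one | C[C@H]1[C@@H](CC[C@](C)(CO)OO)OC1=O | intermediate
25 | caesium (2S)-2-[(3S,6R)-6-(hydroxymethyl)-6-methyl-1,2-dioxan-3-yl]propanoate | [Cs+].[O-]C(=O)[C@@H](C)[C@@H]1CC[C@](C)(CO)OO1 | intermediate
26 | methyl (2S)-2-[(3S,6R)-6-(hydroxymethyl)-6-methyl-1,2-dioxan-3-yl]propanoate | COC(=O)[C@@H](C)[C@@H]1CC[C@](C)(CO)OO1 | intermediate
27 | methyl (2S)-2-[(3S,6R)-6-formyl-6-methyl-1,2-dioxan-3-yl]propanoate | COC(=O)[C@@H](C)[C@@H]1CC[C@](C)(C=O)OO1 | intermediate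
28 | methyl (2S)-2-[(3S,6R)-6-methyl-6-{(E)-2-[(1S,4aR,8aR)-2,5,5,8a-tetramethyl-1,4,4a,5,6,7,8,8a-octahydronaphthalen-1-yl]ethenyl}-1,2-dioxan-3-yl]propanoate | COC(=O)[C@@H](C)[C@@H]1CC[C@](C)(/C=C/[C@H]2C(C)=CC[C@@H]3C(C)(C)CCC[C@]32C)OO1 | intermediate
29 | methyl (2S)-2-[(3S,6S)-6-methyl-6-{2-[(1S,4aR,8aR)-2,5,5,8a-tetramethyl-1,4,4a,5,6,7,8,8a-octahydronaphthalen-1-yl]ethyl}-1,2-dioxan-3-yl]propanoate | COC(=O)[C@@H](C)[C@@H]1CC[C@](C)(CC[C@H]2C(C)=CC[C@@H]3C(C)(C)CCC[C@]32C)OO1 | target

**Totals**
Total step count: 19. Longest linear sequence: 12 (steps 1–10, 18, 19).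

**Three steps most likely to fail**

Step 7. The bridged 6-endo closure onto the sulfolene is untested, and only one C7 epimer of 11 can reach the chair transition state. The fallback sets out from 11 and comes back at 12. Ring A is closed first by a polar epoxide-initiated cyclisation (ZrCl4, CH2Cl2, −78 °C) to 2-{[(1S,3R)-3-hydroxy-2,2-dimethyl-6-methylidenecyclohexyl]methyl}-3-methyl-2,5-dihydrothiophene 1,1-dioxide F1. Its C7 epimers now sit next to fixed stereocentres, so they can be separated and the wrong one re-equilibrated with DBU. The matched epimer is then closed to ring B by a metal-hydride hydrogen-atom-transfer radical reaction (Fe(acac)3, PhSiH3, EtOH, 60 °C): H adds to the exocyclic CH2, and the tertiary C10 radical attacks C9 and fragments as in step 7. NaOH work-up gives 12.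

Step 14. The Lewis-acidic cyclocondensation must tolerate the acid-sensitive 2,2-disubstituted epoxide and a volatile aldehyde. The fallback sets out from 21 and comes back at 23. An Evans boron aldol of (4S)-4-benzyl-3-propanoyl-1,3-oxazolidin-2-one (Bu2BOTf, Et3N, CH2Cl2, −78 °C) with 21 gives the syn adduct (4S)-4-benzyl-3-{(2S,3R)-3-hydroxy-2-methyl-5-[(2S)-2-methyloxiran-2-yl]pentanoyl}-1,3-oxazolidin-2-one F2. LiOH/H2O2 removes the auxiliary to give (2S,3R)-3-hydroxy-2-methyl-5-[(2S)-2-methyloxiran-2-yl]pentanoic acid F3. Carboxyl-activating lactonisation (PhSO2Cl, pyridine, 0 °C, retention at both centres) gives 23.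

Step 16. Hydroperoxide opening of a β-lactone at the alkyl carbon has no direct precedent, and acyl attack or elimination may compete. The fallback sets out from 21 and comes back at 26. Z-selective Still–Gennari olefination of 21 with methyl 2-[bis(2,2,2-trifluoroethoxy)phosphoryl]propanoate (KN(SiMe3)2, 18-crown-6, THF, −78 °C) gives methyl (2Z)-2-methyl-5-[(2S)-2-methyloxiran-2-yl]pent-2-enoate F4. Perhydrolysis as in step 15 gives methyl (2Z,6R)-6-hydroperoxy-7-hydroxy-2,6-dimethylhept-2-enoate F5. Intramolecular oxa-Michael addition (Et2NH, CF3CH2OH, rt) should give the erythro C2/C3 pair by anti addition across the Z-enoate. C3 is not controlled relative to C6 in this closure, so the unwanted diastereomers must be removed by chromatography to give 26.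

**Further compounds**
F1 | step 7 | 2-{[(1S,3R)-3-hydroxy-2,2-dimethyl-6-methylidenecyclohexyl]methyl}-3-methyl-2,5-dihydrothiophene 1,1-dioxide | C=C1CC[C@@H](O)C(C)(C)[C@H]1CC1C(C)=CCS1(=O)=O
F2 | step 14 | (4S)-4-benzyl-3-{(2S,3R)-3-hydroxy-2-methyl-5-[(2S)-2-methyloxiran-2-yl]pentanoyl}-1,3-oxazolidin-2-one | C[C@H](C(=O)N1[C@@H](Cc2ccccc2)COC1=O)[C@H](O)CC[C@@]1(C)CO1
F3 | step 14 | (2S,3R)-3-hydroxy-2-methyl-5-[(2S)-2-methyloxiran-2-yl]pentanoic acid | C[C@H](C(=O)O)[C@H](O)CC[C@@]1(C)CO1
F4 | step 16 | methyl (2Z)-2-methyl-5-[(2S)-2-methyloxiran-2-yl]pent-2-enoate | COC(=O)/C(C)=C\CC[C@@]1(C)CO1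
F5 | step 16 | methyl (2Z,6R)-6-hydroperoxy-7-hydroxy-2,6-dimethylhept-2-enoate | COC(=O)/C(C)=C\CC[C@](C)(CO)OO
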